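The pyridone ring of the quinolone (N1, C2, C3, C4, C4a, C8a) is cut at two bonds. One is the aryl–nitrogen bond N1–C8a. The other is the C2=C3 double bond, the dehydrated aldol link between an acetyl methyl carbon (C3) and a fatty amide carbonyl (C2). This leaves 2'-bromoacetophenone (benzene ring, C4, C3) and hexadecanamide (N1, C2, the C15 chain). A single flask operation, copper-catalysed amidation followed by hydroxide-driven Camps closure, makes both bonds and the ring and delivers 2-pentadecylquinolin-4(1H)-one. The precursors are two bought compounds, so no step precedes the key step, and one N1-methylation follows it.

Key step: step 1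

Remark: 5 is written as its 4(1H)-oxo tautomer, which dominates over the 4-hydroxyquinoline form. The target has no stereocentre and no stereogenic double bond, so its SMILES carries no stereo descriptors.

**Step 1**
Reactants: 1 2'-bromoacetophenone (bromine on the ring, ortho to the acetyl group); 2 hexadecanamide
Product: 5 2-pentadecylquinolin-4(1H)-one, via N-(2-acetylphenyl)hexadecanamide 3 (not isolated), via cyclic hemiaminal 4 (not isolated)
Conditions: CuI (10 mol %), MeNHCH2CH2NHMe (20 mol %), K2CO3 (2 equiv), 1,4-dioxane, 110 °C, Ar; then powdered NaOH (3.5 equiv), same flask, 110 °C; aq. HCl to pH 7
Reagents that add atoms: none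
Why: The step strings together two established reactions, a Goldberg amidation of an ortho-haloaryl ketone with a primary amide and a Camps cyclization of the resulting N-(2-acylaryl)amide, which is the closest known reaction type and covers this substrate class. In the first stage K2CO3 and diamine-ligated monovalent copper turn 2 into a copper amidate, which takes up the C–Br bond of 1 (formally by oxidative addition to trivalent copper, probably helped by the ortho acetyl oxygen) and releases anilide 3 with the N1–C8a bond by reductive elimination; 3 is a hindered, internally hydrogen-bonded secondary amide and should not arylate again. In the second stage hydroxide forms the enolate of the acetyl group, its carbon C3 adds to the amide carbonyl C2 in a 6-(enolendo)-exo-trig closure of the pyridone ring to give hemiaminal 4, and E1cB loss of water sets C2=C3, after which ionisation of 5 makes the sequence irreversible. The selectivity required is between the two Camps modes, C3 onto C2 (4-quinolone series) against the amide α-CH2 onto the ketone carbonyl (2-quinolone series). It is secured by the much higher acidity of the aryl ketone CH3 and by the strong base, which also ionises the N–H and thereby shuts down enolisation on the amide side; for this reason NaOH is added as soon as the coupling is over and the milder carbonate base is not relied on for the closure. The only stereocentre that appears, C2 of 4, forms as a racemate and vanishes on dehydration, so no stereocontrol is needed.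

**Step 2**
Reactants: 5 2-pentadecylquinolin-4(1H)-one; 6 iodomethane
Product: 7 1-methyl-2-pentadecylquinolin-4(1H)-one
Conditions: NaH (1.2 equiv), THF, 0 °C to rt; MeI (2 equiv), rt to 40 °C; chromatography on silica
Reagents that add atoms: iodomethane 6, CI
Why: This is an SN2 N-alkylation of the ambident anion of a 4-quinolone, in which the sodium ion stays paired with the hard O4 terminus in THF, so the soft electrophile MeI should be taken up at N1 to give the vinylogous amide, the more stable of the two possible methylation products, while the alkyl chain, the C4 carbonyl and the arene are inert.

**Compound list**
1 | 2'-bromoacetophenone, 1-(2-bromophenyl)ethanone (ring bromide, not phenacyl bromide) | CC(=O)c1ccccc1Br | starting material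
2 | hexadecanamide (palmitamide) | CCCCCCCCCCCCCCCC(N)=O | starting material
3 | N-(2-acetylphenyl)hexadecanamide | CCCCCCCCCCCCCCCC(=O)Nc1ccccc1C(C)=O | intermediate
4 | rac-2-hydroxy-2-pentadecyl-2,3-dihydroquinolin-4(1H)-one (cyclic hemiaminal, transient) | CCCCCCCCCCCCCCCC1(O)CC(=O)c2ccccc2N1 | intermediate
5 | 2-pentadecylquinolin-4(1H)-one | CCCCCCCCCCCCCCCc1cc(=O)c2ccccc2[nH]1 | intermediate
6 | iodomethane | CI | starting material
7 | 1-methyl-2-pentadecylquinolin-4(1H)-one | CCCCCCCCCCCCCCCc1cc(=O)c2ccccc2n1C | target

Total step count: 2
Longest linear sequence: 2 steps (1 to 5 to 7)

**Steps most likely to fail**
The route has only two steps, so the ranking holds two entries.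

1. Step 1.
   - Risk: the waxy, poorly soluble primary amide may couple sluggishly at the ortho-substituted bromide. The methyl ketone may self-condense under base during the long heating. Hydroxide may cleave the anilide before it cyclises. Enolisation on the amide side may divert material into the other Camps mode.
   - Fallback (sets out from 1, comes back at 7): the order of bond formation is inverted, so that C2–C3 is made first and N1–C8a last. Crossed Claisen condensation of 1 with methyl hexadecanoate (NaH, THF, reflux) should give 1-(2-bromophenyl)octadecane-1,3-dione F1. Methylamine in ethanol then condenses at the more electrophilic aliphatic carbonyl to give the internally hydrogen-bonded enaminone (Z)-1-(2-bromophenyl)-3-(methylamino)octadec-2-en-1-one F2. An intramolecular Ullmann-type N-arylation (CuI, MeNHCH2CH2NHMe, K2CO3, DMSO, 80 °C) closes the pyridone ring and should give 7 directly. This sequence has no competing ring-closure mode, and the N-methyl group is in place from the start, so step 2 is bypassed as well.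

2. Step 2.
   - Risk: alkylation may compete at O4, favoured by crowding of N1 between the C2 chain and the peri C8–H. Two lipophilic isomers would then have to be separated.
   - Fallback (sets out from 5, comes back at 7): the oxygen is taken out of play before the methyl group is introduced. POCl3 at reflux should convert 5 into 4-chloro-2-pentadecylquinoline F3, in which N1 is the only nucleophilic site. MeOTf in CH2Cl2 at rt quaternises it to 4-chloro-1-methyl-2-pentadecylquinolinium trifluoromethanesulfonate F4. Aqueous NaOH in THF then displaces the activated C4 chloride by addition–elimination and should give 7.

**Further compounds**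
F1 | step 1 | 1-(2-bromophenyl)octadecane-1,3-dione | CCCCCCCCCCCCCCCC(=O)CC(=O)c1ccccc1Br
F2 | step 1 | (Z)-1-(2-bromophenyl)-3-(methylamino)octadec-2-en-1-one | CCCCCCCCCCCCCCC/C(NC)=C/C(=O)c1ccccc1Br
F3 | step 2 | 4-chloro-2-pentadecylquinoline | CCCCCCCCCCCCCCCc1cc(Cl)c2ccccc2n1
F4 | step 2 | 4-chloro-1-methyl-2-pentadecylquinolinium trifluoromethanesulfonate | CCCCCCCCCCCCCCCc1cc(Cl)c2ccccc2[n+]1C.[O-]S(=O)(=O)C(F)(F)F
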